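## The problem

The target is a bicyclic lactone. For this proposal the ten-membered carbocycle is numbered C1 (ketone), C2 (carrying the exocyclic methylene), C3 (CH2), C4 (acetoxy carbon), C5, C6, C7=C8 (methyl on C8), C9 and C10. The butenolide is fused across C5–C6: C5 is its β-carbon, C6 its γ-carbon (bearing the ring oxygen), and its α-carbon C11 carries the lactone carbonyl and the acetoxymethyl carbon C13.

A synthesis has to assemble a fully substituted C5=C11 alkene with three different carbon branches in fixed positions, a (Z)-trisubstituted C7=C8 alkene, and a strained medium ring. There are only two stereocenters, C4 (S) and C6 (R). They are 1,3-related across the sp2 carbon C5, so neither can be trusted to control the other and each has to be set by a reagent. Once C6 exists, however, errors at C4 show up as separable diastereomers.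

Several groups will not survive rough treatment:
- the C2-methylene C1-ketone is a Michael acceptor prone to polymerisation;
- C6–H is allylic and vinylogously acidic, so base can epimerise it;
- the two allylic acetates and the allylic lactone bond C6–O can be ionised by low-valent metals.

The enabling feature is that ketone carbon C1 is bonded directly to C2, which bears the exocyclic CH2 inside the ten-membered ring. In reduced form this is a 2-substituted allylic alcohol, which is what forms when an aldehyde carbon (C1) is joined to the internal carbon of a terminal alkyne (C2).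

## Retrosynthesis

**End game (28 to 24).** The acetates and the enone are introduced last, because neither tolerates zerovalent nickel or base. Target 28 comes from diol 27 by acetylation, 27 from bis-silyl enone 26 by desilylation, and 26 from allylic alcohol 25 by oxidation. Alcohol 25 comes from the triethylsilyl ether 24, whose silyl group differs from the two tert-butyldimethylsilyl (TBS) ethers so that only C1 is unmasked.

**Ring closure (24 to 23).** The C1–C2 bond is cut, giving ynal 23 with a terminal alkyne (C3–C2≡CH) and the aldehyde C1. Cuts at C2–C3 or C3–C4 would place enolate or carbanion chemistry next to the butenolide; a cut at C9–C10 would give no handle for the methylene group. The C1–C2 cut needs no stereocontrol, uses two robust termini, and leaves the rigid butenolide and (Z)-alkene segment intact. The forward reaction must close at the internal alkyne carbon (exo) and beat oligomerisation.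

**Alkyne arm (23 to 19 + 20).** Ynal 23 is the unmasked form of acetal 22, the silyl ether of homopropargylic alcohol 21. Cutting C3–C4 leads to butenolide aldehyde 19 and allenylboronate 20. The alternative C4–C5 cut would require a butenolide β-metal species and the unstable 3-butynal. The forward step must set C4 (S) by catalyst control on a hindered conjugated aldehyde.

**Differentiating C4 and C13 (19 to 15 + 10).** Aldehyde 19 arises from alcohol 18, liberated from 4-methoxybenzyl (PMB) ether 17. The TBS-protected C13 arm in 17 comes from alcohol 16, and the C11–C13 bond is cut back to α-iodobutenolide 15 and (tributylstannyl)methanol 10. Cross-coupling on an alkenyl iodide is preferred to direct trapping with formaldehyde because it is the more dependable way to place C13.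

**Tetrasubstituted butenolide (15 to 9 + 12).** Three bonds are cut: C4–C5, C11–I and the lactone C–O. This leads to γ-hydroxy ynoate 9 and alkoxymethylstannane 12 (made from 10 and chloride 11). Anti-carbomagnesiation of a propargylic alcohol with CO2 trapping was considered, but it needs a Grignard formyl equivalent that does not exist in useful form. Condensation on an α-hydroxy ketone would endanger C6. Syn-carbocupration of the ynoate fixes the alkene geometry and lactonises by itself.

**C6 stereocenter (9 to 7 + 8).** The C5–C6 bond is cut to (Z)-enal 7 and methyl propiolate 8, which supplies C5, C11 and the lactone carbonyl. The forward reaction is a catalytic asymmetric alkynylation that sets C6 (R).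

**(Z)-Alkene (7 to 5 to 1 + 2).** The C6–C7 bond is cut by formylation of the alkenyllithium from iodide 5. Iodide 5 is cut at C8–C9 to bromide 1 (via its Grignard reagent) and propyne 2. Syn-carbocupration gives the (Z)-trisubstituted alkene with a certainty that carbonyl olefination cannot match.

## Roads not taken

**Alternative 1: anionic oxy-Cope ring expansion.**
- Cut: C3–C4, formed by a [3,3] shift.
- Forward step: KH and a crown ether convert dialkenylcyclohexenol A1 into its alkoxide. A chair transition state forms C3–C4, opens the six-membered ring to the ten-membered one, and the resulting C1–C2 enolate expels methoxide to give methylene ketone A2.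
- Merits: the ring is made by a unimolecular ring expansion, so no high dilution is needed and medium-ring closure is not fought directly. C4 is set by the enol ether geometry, and the enone appears in the same operation.
- Weak points: A2 has no lactone and no oxygen at C6. The butenolide would have to be built afterwards by oxidising the exocyclic diene beside a free methylene ketone and the C7=C8 alkene. C6 would then be set late, under substrate control, in a flexible ring. The enone is also generated in a strongly basic medium containing methoxide, and A1 needs a geometrically pure enol ether and a trans-dialkenyl carbinol.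
- Comparison: as a ring construction this road is safer than the chosen one. The chosen plan sets against it that both stereocenters and the complete butenolide are in place before the ring closes, leaving only protecting-group and oxidation-state changes afterwards.

**Alternative 2: phosphine-catalysed epoxide opening.**
- Cut: C2–C3.
- Forward step: PMe3 adds to the vinyl ketone of epoxy enone A3. The zwitterionic enolate attacks the epoxide CH2 (C3) through C2, and loss of the phosphine gives hydroxy enone A4.
- Merits: the ring closure delivers the methylene ketone at the correct oxidation level and frees C4–OH with the configuration of the epoxide. No oxidation follows, the end game is about two steps shorter, and no metal is present that could ionise allylic C–O bonds.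
- Weak points: this alkylative cyclisation is established for five- and six-membered rings. For a ten-membered ring the zwitterion is more likely to add to a second enone. The epoxide is allylic to the butenolide alkene, so SN2′ opening or ionisation competes, and the phosphine and the basic zwitterion threaten the butenolide and C6–H. A free vinyl ketone must also be carried into the step.
- Comparison: this road is better in redox and step economy after ring closure. The chosen plan sets against it a ring closure with precedent close to the required ring size and a ketone that stays masked until the end.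

**Alternative 3: decarboxylative ring contraction.**
- Cut: C9–C10.
- Forward step: Pd2(dba)3 (zerovalent palladium) with a phosphine ionises the allylic ester of twelve-membered keto lactone A5. CO2 is lost and the C10 enolate attacks the primary allyl terminus C9, giving A6, which is the same compound as 26.
- Merits: a twelve-membered lactone is easier to close than a ten-membered carbocycle. The contraction occurs within an ion pair without dilution. It reaches 26 directly, saving the silyl cleavage and oxidation of the chosen route.
- Weak points: the C7=C8 geometry has to be re-formed from a π-allyl complex that can isomerise. The lactone bond C6–O is allylic to the same π-system and can be ionised or eliminated by palladium. A5 is a β-keto ester of a methylene ketone, a doubly activated acceptor that is hard to prepare and handle.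
- Comparison: this road is better in convergence on 26 and in ease of the macrocyclic step. The chosen plan sets against it that C7=C8 and C6–O are never touched by the ring-forming metal and that the exocyclic methylene is placed by construction.

Key step: step 13

Remark (assumption): the ligand in step 3 and the acid in step 10 are named by the sense expected from the accepted transition-state models; the antipode, equally available, would be used if the sense proved opposite.

Remark (assumption): the C1 configuration formed in step 13 is immaterial; 24 and 25 would be carried as C1 epimers and are drawn as the (1S) epimers.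

Abbreviations: TBS, tert-butyldimethylsilyl; TES, triethylsilyl; PMB, 4-methoxybenzyl; DDQ, 2,3-dichloro-5,6-dicyano-1,4-benzoquinone; CSA, camphorsulfonic acid; PPTS, pyridinium 4-toluenesulfonate; NMP, N-methylpyrrolidone; IPr, 1,3-bis(2,6-diisopropylphenyl)imidazol-2-ylidene; TRIP, 3,3′-bis(2,4,6-triisopropylphenyl)-1,1′-binaphthyl-2,2′-diyl hydrogen phosphate.

## Route

Step 1
Reactants: 1 2-(2-bromoethyl)-1,3-dioxolane; 2 propyne
Product: 5 2-[(3Z)-4-iodo-3-methylbut-3-en-1-yl]-1,3-dioxolane, via Grignard reagent 3 (not isolated), via vinylcopper 4 (not isolated)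
Conditions: Mg, THF, 20 °C; CuBr·SMe2, Et2O/SMe2, −45 °C; propyne, −25 °C; I2, THF, −50 → 0 °C
Reagents that add atoms: iodine, II
Why: Syn-carbocupration of a terminal alkyne places the alkyl group on the internal carbon and copper on the terminus, cis to each other, and iodinolysis proceeds with retention. This fixes the (Z)-C7=C8 geometry of the target.

Step 2
Reactants: 5 2-[(3Z)-4-iodo-3-methylbut-3-en-1-yl]-1,3-dioxolane
Product: 7 (2Z)-5-(1,3-dioxolan-2-yl)-3-methylpent-2-enal, via vinyllithium 6 (not isolated)
Conditions: t-BuLi (2.1 equiv), Et2O, −78 °C; DMF, −78 → 0 °C; aq. NH4Cl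
Reagents that add atoms: N,N-dimethylformamide, CN(C)C=O
Why: Iodine–lithium exchange retains the alkene geometry and the alkenyllithium is formylated by DMF (Bouveault-type aldehyde synthesis). The dioxolane is inert to the organolithium.

Step 3
Reactants: 7 (2Z)-5-(1,3-dioxolan-2-yl)-3-methylpent-2-enal; 8 methyl propiolate
Product: 9 methyl (4R,5Z)-8-(1,3-dioxolan-2-yl)-4-hydroxy-6-methyloct-5-en-2-ynoate
Conditions: Me2Zn, (S,S)-ProPhenol (20 mol %), Ph3P=O (40 mol %), toluene, 0–4 °C
Reagents that add atoms: none
Why: Catalytic asymmetric alkynylation of an enal by the zinc acetylide of the propiolate inside the dinuclear zinc–ProPhenol complex; the ligand selects the aldehyde face and so sets C6 (R). Enals are good substrates, and the ester, the acetal and the (Z)-alkene are spectators.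

Step 4
Reactants: 10 (tributylstannyl)methanol; 11 4-methoxybenzyl chloride
Product: 12 tributyl{[(4-methoxybenzyl)oxy]methyl}stannane
Conditions: NaH, THF/DMF, 0 °C; 11, Bu4NI (cat.), 20 °C
Reagents that add atoms: none
Why: Williamson ether synthesis on the primary stannyl alcohol; the C–Sn bond is stable to NaH and to the benzylic chloride.

Step 5
Reactants: 9 methyl (4R,5Z)-8-(1,3-dioxolan-2-yl)-4-hydroxy-6-methyloct-5-en-2-ynoate; 12 tributyl{[(4-methoxybenzyl)oxy]methyl}stannane
Product: 15 (5R)-5-[(1Z)-4-(1,3-dioxolan-2-yl)-2-methylbut-1-en-1-yl]-3-iodo-4-{[(4-methoxybenzyl)oxy]methyl}furan-2(5H)-one, via alkoxymethyllithium 13 (not isolated), via lithium dialkylcuprate 14 (not isolated)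
Conditions: 12, n-BuLi, THF, −78 °C; CuBr·SMe2, −78 → −50 °C; 9 pre-treated with LiN(SiMe3)2 (1 equiv, −78 °C); I2, −78 → 0 °C; then CSA (cat.), CH2Cl2, 20 °C
Reagents that add atoms: iodine, II
Why: Tin–lithium exchange gives the α-alkoxymethyllithium, whose Gilman cuprate adds syn across the ynoate (conjugate carbocupration), placing the new CH2 on C5 and copper on C11; iodinolysis retains the geometry. Because the addition is syn, the C6 oxygen and the ester are cis and lactonise, so ring closure also confirms the alkene geometry. C6 itself is not touched.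

Step 6
Reactants: 15 (5R)-5-[(1Z)-4-(1,3-dioxolan-2-yl)-2-methylbut-1-en-1-yl]-3-iodo-4-{[(4-methoxybenzyl)oxy]methyl}furan-2(5H)-one; 10 (tributylstannyl)methanol
Product: 16 (5R)-5-[(1Z)-4-(1,3-dioxolan-2-yl)-2-methylbut-1-en-1-yl]-3-(hydroxymethyl)-4-{[(4-methoxybenzyl)oxy]methyl}furan-2(5H)-one
Conditions: Pd2(dba)3 (5 mol %), AsPh3 (20 mol %), CuI (10 mol %), NMP, 45 °C
Reagents that add atoms: none
Why: Stille coupling of an α-iodobutenolide with (tributylstannyl)methanol, a standard hydroxymethyl transfer (oxidative addition, oxygen-assisted Sn-to-Pd transfer of CH2OH, reductive elimination). The neutral medium spares C6–H.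

Step 7
Reactants: 16 (5R)-5-[(1Z)-4-(1,3-dioxolan-2-yl)-2-methylbut-1-en-1-yl]-3-(hydroxymethyl)-4-{[(4-methoxybenzyl)oxy]methyl}furan-2(5H)-one
Product: 17 (5R)-3-{[(tert-butyldimethylsilyl)oxy]methyl}-5-[(1Z)-4-(1,3-dioxolan-2-yl)-2-methylbut-1-en-1-yl]-4-{[(4-methoxybenzyl)oxy]methyl}furan-2(5H)-one
Conditions: TBSCl, imidazole, DMF, 0 → 20 °C
Reagents that add atoms: tert-butyldimethylsilyl chloride, CC(C)(C)[Si](C)(C)Cl
Why: Standard silylation of a primary allylic alcohol; the TBS ether is the nickel-compatible stand-in for the C13 acetate.

Step 8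
Reactants: 17 (5R)-3-{[(tert-butyldimethylsilyl)oxy]methyl}-5-[(1Z)-4-(1,3-dioxolan-2-yl)-2-methylbut-1-en-1-yl]-4-{[(4-methoxybenzyl)oxy]methyl}furan-2(5H)-one
Product: 18 (5R)-3-{[(tert-butyldimethylsilyl)oxy]methyl}-5-[(1Z)-4-(1,3-dioxolan-2-yl)-2-methylbut-1-en-1-yl]-4-(hydroxymethyl)furan-2(5H)-one
Conditions: DDQ, CH2Cl2/pH 7 buffer, 0 °C
Reagents that add atoms: none
Why: Oxidative cleavage of the PMB ether by DDQ (benzylic hydride abstraction, hydrolysis of the oxocarbenium ion). Buffered conditions leave the silyl ether, the acetal and both alkenes alone.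

Step 9
Reactants: 18 (5R)-3-{[(tert-butyldimethylsilyl)oxy]methyl}-5-[(1Z)-4-(1,3-dioxolan-2-yl)-2-methylbut-1-en-1-yl]-4-(hydroxymethyl)furan-2(5H)-one
Product: 19 (5R)-3-{[(tert-butyldimethylsilyl)oxy]methyl}-5-[(1Z)-4-(1,3-dioxolan-2-yl)-2-methylbut-1-en-1-yl]-4-formylfuran-2(5H)-one
Conditions: Dess–Martin periodinane, NaHCO3, CH2Cl2, 0 → 20 °C
Reagents that add atoms: none
Why: Dess–Martin oxidation of a primary allylic alcohol under buffered, non-basic conditions; neither over-oxidation nor epimerisation at C6 is expected.

Step 10
Reactants: 19 (5R)-3-{[(tert-butyldimethylsilyl)oxy]methyl}-5-[(1Z)-4-(1,3-dioxolan-2-yl)-2-methylbut-1-en-1-yl]-4-formylfuran-2(5H)-one; 20 allenylboronic acid pinacol ester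
Product: 21 (5R)-3-{[(tert-butyldimethylsilyl)oxy]methyl}-5-[(1Z)-4-(1,3-dioxolan-2-yl)-2-methylbut-1-en-1-yl]-4-[(1S)-1-hydroxybut-3-yn-1-yl]furan-2(5H)-one
Conditions: (S)-TRIP (10 mol %), 4 Å molecular sieves, toluene, −20 °C; aqueous work-up
Reagents that add atoms: none
Why: Chiral phosphoric acid-catalysed propargylation: the acid hydrogen-bonds to a boronate oxygen in a closed six-membered SE2′ transition state and selects the aldehyde face, so the catalyst sets C4 (S); the remote C6 centre should only modulate the level. The allenyl-to-propargyl transposition is inherent in the cyclic transition state.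

Step 11
Reactants: 21 (5R)-3-{[(tert-butyldimethylsilyl)oxy]methyl}-5-[(1Z)-4-(1,3-dioxolan-2-yl)-2-methylbut-1-en-1-yl]-4-[(1S)-1-hydroxybut-3-yn-1-yl]furan-2(5H)-one
Product: 22 (5R)-4-[(1S)-1-{[tert-butyldimethylsilyl]oxy}but-3-yn-1-yl]-3-{[(tert-butyldimethylsilyl)oxy]methyl}-5-[(1Z)-4-(1,3-dioxolan-2-yl)-2-methylbut-1-en-1-yl]furan-2(5H)-one
Conditions: TBSOTf, 2,6-lutidine, CH2Cl2, −78 °C
Reagents that add atoms: tert-butyldimethylsilyl triflate, CC(C)(C)[Si](C)(C)OS(=O)(=O)C(F)(F)F
Why: Silylation of a hindered secondary alcohol with a silyl triflate and a hindered pyridine base; at −78 °C the dioxolane should not be attacked.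

Step 12
Reactants: 22 (5R)-4-[(1S)-1-{[tert-butyldimethylsilyl]oxy}but-3-yn-1-yl]-3-{[(tert-butyldimethylsilyl)oxy]methyl}-5-[(1Z)-4-(1,3-dioxolan-2-yl)-2-methylbut-1-en-1-yl]furan-2(5H)-one
Product: 23 (4Z)-5-[(2R)-3-[(1S)-1-{[tert-butyldimethylsilyl]oxy}but-3-yn-1-yl]-4-{[(tert-butyldimethylsilyl)oxy]methyl}-5-oxo-2,5-dihydrofuran-2-yl]-4-methylpent-4-enal
Conditions: TESOTf, 2,6-lutidine, CH2Cl2, 0 °C; then H2O
Reagents that add atoms: water, O
Why: Chemoselective cleavage of an aldehyde-derived cyclic acetal by a silyl triflate and a hindered pyridine: one acetal oxygen is silylated, the oxocarbenium ion is captured by the pyridine, and water hydrolyses the pyridinium adduct. No protic acid is present, so both TBS ethers and the (Z)-alkene survive.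

Step 13
Reactants: 23 (4Z)-5-[(2R)-3-[(1S)-1-{[tert-butyldimethylsilyl]oxy}but-3-yn-1-yl]-4-{[(tert-butyldimethylsilyl)oxy]methyl}-5-oxo-2,5-dihydrofuran-2-yl]-4-methylpent-4-enal
Product: 24 ten-membered carbocycle fused at C5–C6 to the butenolide: C1 triethylsilyloxy (epimers; 1S drawn), C2 exocyclic methylene, (4S)-OTBS, (6R), (7Z), C11 CH2OTBS
Conditions: Ni(cod)2 (20 mol %, zerovalent nickel) premixed with IPr (20 mol %), Et3SiH (5 equiv), THF, slow addition of 23 to 0.003 M, 25–45 °C
Reagents that add atoms: triethylsilane, CC[SiH](CC)CC
Why: Nickel-catalysed reductive alkyne–aldehyde coupling run intramolecularly (reductive ynal macrocyclisation), a known reaction type whose exo-selective form is documented mainly for rings of eleven or more members. Zerovalent nickel carrying one bulky carbene binds the alkyne and the C1 aldehyde and undergoes oxidative cyclisation to an oxanickelacyclopentene; the bulky ligand places the unsubstituted alkyne terminus next to nickel, so the C1–C2 bond forms at the internal alkyne carbon. σ-Bond metathesis of Et3SiH with the Ni–O bond and C–H reductive elimination release the silyl ether and return zerovalent nickel. The ten-membered carbocycle therefore closes in the exo mode with respect to the alkyne; the endo mode would give an eleven-membered ring with an endocyclic alkene. The new C1 stereocenter is left to the substrate conformation and needs no control, because both epimers give the same ketone in step 15. The step needs exo over endo regioselectivity, secured by ligand bulk acting on a terminal, electronically unbiased alkyne. It also needs cyclisation over oligomerisation, favoured by slow addition and by the bend that the (Z)-C7=C8 alkene and the planar butenolide impose on the chain. Chemoselectivity rests on silyl ethers in place of acetates, on steric shielding of the tetrasubstituted butenolide alkene, and on pre-forming the 1:1 nickel–carbene complex so that no free carbene can epimerise C6.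

Step 14
Reactants: 24 macrocyclic C1 triethylsilyl ether
Product: 25 macrocyclic C1 allylic alcohol: C1 hydroxyl (epimers; 1S drawn), C2 methylene, (4S)-OTBS, (6R), (7Z), C11 CH2OTBS
Conditions: PPTS (cat.), MeOH/CH2Cl2, 0 °C
Reagents that add atoms: none
Why: Acid-catalysed methanolysis should cleave the TES ether much faster than the two bulkier TBS ethers (selective desilylation by steric differentiation).

Step 15
Reactants: 25 macrocyclic C1 allylic alcohol
Product: 26 bis-TBS methylene ketone: C1 ketone, C2 methylene, (4S)-OTBS, (6R), (7Z), C11 CH2OTBS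
Conditions: Dess–Martin periodinane, NaHCO3, CH2Cl2, 0 °C
Reagents that add atoms: none
Why: Dess–Martin oxidation of a secondary allylic alcohol; both C1 epimers converge on the enone. The neutral buffered medium avoids conjugate addition to the new methylene ketone.

Step 16
Reactants: 26 bis-TBS methylene ketone
Product: 27 diol: C1 ketone, C2 methylene, (4S)-hydroxyl, (6R), (7Z), C11 CH2OH
Conditions: HF·pyridine, pyridine, THF, 0 → 20 °C
Reagents that add atoms: none
Why: Fluoride-mediated desilylation with buffered HF·pyridine is acidic rather than basic, so neither the methylene ketone nor C6–H meets a base. Closure of the C4 hydroxyl onto the enone would be a disfavoured 5-endo process.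

Step 17
Reactants: 27 diol
Product: 28 target, (4S,6R,7Z)-diacetate
Conditions: Ac2O, pyridine, DMAP (cat.), CH2Cl2, 0 °C
Reagents that add atoms: acetic anhydride, CC(=O)OC(C)=O
Why: Acetylation of the primary and the secondary alcohol under nucleophilic catalysis at low temperature completes the target.

## Compound list

1 | 2-(2-bromoethyl)-1,3-dioxolane | BrCCC1OCCO1 | starting material
2 | propyne | CC#C | starting material
3 | [2-(1,3-dioxolan-2-yl)ethyl]magnesium bromide | Br[Mg]CCC1OCCO1 | intermediate (not isolated)
4 | (Z)-[4-(1,3-dioxolan-2-yl)-2-methylbut-1-en-1-yl]copper | [Cu]/C=C(/C)CCC1OCCO1 | intermediate (not isolated)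
5 | 2-[(3Z)-4-iodo-3-methylbut-3-en-1-yl]-1,3-dioxolane | I/C=C(/C)CCC1OCCO1 | intermediate
6 | (Z)-[4-(1,3-dioxolan-2-yl)-2-methylbut-1-en-1-yl]lithium | [Li]/C=C(/C)CCC1OCCO1 | intermediate (not isolated)
7 | (2Z)-5-(1,3-dioxolan-2-yl)-3-methylpent-2-enal | O=C/C=C(/C)CCC1OCCO1 | intermediate
8 | methyl propiolate | C#CC(=O)OC | starting material
9 | methyl (4R,5Z)-8-(1,3-dioxolan-2-yl)-4-hydroxy-6-methyloct-5-en-2-ynoate | COC(=O)C#C[C@H](O)/C=C(/C)CCC1OCCO1 | intermediate
10 | (tributylstannyl)methanol | CCCC[Sn](CCCC)(CCCC)CO | starting material
11 | 4-methoxybenzyl chloride | COc1ccc(CCl)cc1 | starting material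
12 | tributyl{[(4-methoxybenzyl)oxy]methyl}stannane | CCCC[Sn](CCCC)(CCCC)COCc1ccc(OC)cc1 | intermediate
13 | {[(4-methoxybenzyl)oxy]methyl}lithium | [Li]COCc1ccc(OC)cc1 | intermediate (not isolated)
14 | lithium bis{[(4-methoxybenzyl)oxy]methyl}cuprate | [Li+].COc1ccc(COC[Cu-]COCc2ccc(OC)cc2)cc1 | intermediate (not isolated)
15 | (5R)-3-iodo-4-(PMB-oxymethyl) butenolide with the (1Z)-4-(1,3-dioxolan-2-yl)-2-methylbut-1-enyl group on C5 | COc1ccc(COCC2=C(I)C(=O)O[C@@H]2/C=C(/C)CCC3OCCO3)cc1 | intermediate
16 | (5R)-3-(hydroxymethyl)-4-(PMB-oxymethyl) butenolide, same C5 side chain | COc1ccc(COCC2=C(CO)C(=O)O[C@@H]2/C=C(/C)CCC3OCCO3)cc1 | intermediate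
17 | (5R)-3-(TBS-oxymethyl)-4-(PMB-oxymethyl) butenolide, same C5 side chain | COc1ccc(COCC2=C(CO[Si](C)(C)C(C)(C)C)C(=O)O[C@@H]2/C=C(/C)CCC3OCCO3)cc1 | intermediate
18 | (5R)-3-(TBS-oxymethyl)-4-(hydroxymethyl) butenolide, same C5 side chain | OCC1=C(CO[Si](C)(C)C(C)(C)C)C(=O)O[C@@H]1/C=C(/C)CCC2OCCO2 | intermediate
19 | (5R)-3-(TBS-oxymethyl)-4-formyl butenolide, same C5 side chain | O=CC1=C(CO[Si](C)(C)C(C)(C)C)C(=O)O[C@@H]1/C=C(/C)CCC2OCCO2 | intermediate
20 | allenylboronic acid pinacol ester | C=C=CB1OC(C)(C)C(C)(C)O1 | starting material
21 | (5R)-3-(TBS-oxymethyl)-4-[(1S)-1-hydroxybut-3-yn-1-yl] butenolide, same C5 side chain | C#CC[C@H](O)C1=C(CO[Si](C)(C)C(C)(C)C)C(=O)O[C@@H]1/C=C(/C)CCC2OCCO2 | intermediate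
22 | bis-TBS ether of 21 (acetal) | C#CC[C@H](O[Si](C)(C)C(C)(C)C)C1=C(CO[Si](C)(C)C(C)(C)C)C(=O)O[C@@H]1/C=C(/C)CCC2OCCO2 | intermediate
23 | bis-TBS butenolide ynal (precursor of the key step) | C#CC[C@H](O[Si](C)(C)C(C)(C)C)C1=C(CO[Si](C)(C)C(C)(C)C)C(=O)O[C@@H]1/C=C(/C)CCC=O | intermediate
24 | macrocyclic C1 triethylsilyl ether, C2 methylene, (4S)-OTBS, (6R), (7Z), C11 CH2OTBS (C1 epimers, 1S drawn) | C=C1C[C@H](O[Si](C)(C)C(C)(C)C)C2=C(CO[Si](C)(C)C(C)(C)C)C(=O)O[C@@H]2/C=C(/C)CC[C@@H]1O[Si](CC)(CC)CC | intermediate (product of the key step)
25 | macrocyclic C1 allylic alcohol (C1 epimers, 1S drawn) | C=C1C[C@H](O[Si](C)(C)C(C)(C)C)C2=C(CO[Si](C)(C)C(C)(C)C)C(=O)O[C@@H]2/C=C(/C)CC[C@@H]1O | intermediate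
26 | bis-TBS methylene ketone | C=C1C[C@H](O[Si](C)(C)C(C)(C)C)C2=C(CO[Si](C)(C)C(C)(C)C)C(=O)O[C@@H]2/C=C(/C)CCC1=O | intermediate
27 | diol methylene ketone | C=C1C[C@H](O)C2=C(CO)C(=O)O[C@@H]2/C=C(/C)CCC1=O | intermediate
28 | CNP0239761.1, (4S,6R,7Z)-diacetate | C=C1C[C@H](OC(C)=O)C2=C(COC(C)=O)C(=O)O[C@@H]2/C=C(/C)CCC1=O | target

## Step count and risk

Total: 17 steps. Longest linear sequence: 16 steps (steps 1–3 and 5–17); step 4 is a one-step branch.

**Step 13 (key step).** Three things may go wrong. Closure may occur at the terminal alkyne carbon, giving the eleven-membered endo ring. Intermolecular coupling may outrun closure of the strained ten-membered ring. Nickel may insert into the allylic lactone bond C6–O or simply hydrosilylate the aldehyde. All three are plausible because the ring is smaller than in the usual precedent and the substrate carries an allylic ester.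

Fallback, from 19 back to 25: the alkyne is replaced by a 2-bromoalkene so that the regiochemistry is fixed by constitution and the ring is closed with chromium. Aldehyde 19 would be allylated with 2-bromoallylboronic acid pinacol ester under the chiral phosphoric acid conditions of step 10 to give the bromoallyl carbinol F1. Silylation as in step 11 gives the bis-TBS ether F2, and acetal cleavage as in step 12 gives the bromo aldehyde F3. An intramolecular Nozaki–Hiyama–Kishi reaction (CrCl2, catalytic NiCl2, DMSO/THF, high dilution) would form C1–C2 and deliver allylic alcohol 25 directly.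

**Step 5.** The α-alkoxymethyl group may transfer sluggishly to a hindered ynoate that carries a neighbouring alkoxide. The α-cuprio ester may lose its syn geometry through the allenoate before iodination. Protonation may compete with iodination.

Fallback, from 9 back to 15: both C–X bonds are made without an organocopper. Addition of Me3SnSnMe3 across the ynoate with Pd(PPh3)4 is syn, and lactonisation would give the bis(trimethylstannyl)butenolide F4. Iodine converts it into the diiodobutenolide F5. A Stille coupling with 10, expected at the more electrophilic C5-bound (β) position first, gives the iodo alcohol F6. Etherification with 4-methoxybenzyl trichloroacetimidate and catalytic acid returns 15.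

**Step 10.** Facial selectivity may be poor, because the aldehyde is flanked by two substituents and the catalyst may be mismatched with the C6 centre. Uncatalysed background addition may erode it further.

Fallback, from 19 back to 21: C4 is set by reduction instead of addition. An indium-mediated Barbier reaction with 3-bromo-1-(trimethylsilyl)propyne would give the silylated homopropargylic alcohol F7 as C4 epimers. Dess–Martin oxidation gives the ynone F8. Corey–Bakshi–Shibata reduction with catecholborane at −78 °C, with the oxazaborolidine enantiomer chosen for the (S) face, gives the (S)-alcohol F9. Silver-mediated removal of the alkynyl silyl group (AgNO3, 2,6-lutidine, aqueous acetone) returns 21.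

**Step 16 (with step 17).** The hindered secondary TBS ether may cleave slowly. During that time pyridine or fluoride may add to the methylene ketone, or the enone may polymerise.

Fallback, from 23 to 28: the enone is unveiled last. Step 13 would be run with i-Pr3SiH to give the C1 triisopropylsilyl ether F10. Controlled HF·pyridine removes the two TBS groups to give the diol F11. Acetylation gives the diacetate F12. Longer exposure to HF·pyridine cleaves the triisopropylsilyl ether to the allylic alcohol F13. Dess–Martin oxidation then gives 28 directly.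

## Further compounds

F1 | step 13 | (5R)-4-[(1S)-3-bromo-1-hydroxybut-3-en-1-yl]-3-(TBS-oxymethyl) butenolide with the C5 dioxolanyl side chain | C=C(Br)C[C@H](O)C1=C(CO[Si](C)(C)C(C)(C)C)C(=O)O[C@@H]1/C=C(/C)CCC2OCCO2
F2 | step 13 | bis-TBS ether of F1 | C=C(Br)C[C@H](O[Si](C)(C)C(C)(C)C)C1=C(CO[Si](C)(C)C(C)(C)C)C(=O)O[C@@H]1/C=C(/C)CCC2OCCO2
F3 | step 13 | bis-TBS bromoalkenyl aldehyde | C=C(Br)C[C@H](O[Si](C)(C)C(C)(C)C)C1=C(CO[Si](C)(C)C(C)(C)C)C(=O)O[C@@H]1/C=C(/C)CCC=O
F4 | step 5 | (5R)-3,4-bis(trimethylstannyl) butenolide with the C5 dioxolanyl side chain | C[Sn](C)(C)C1=C([Sn](C)(C)C)C(=O)O[C@@H]1/C=C(/C)CCC2OCCO2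
F5 | step 5 | (5R)-3,4-diiodo butenolide with the C5 dioxolanyl side chain | IC1=C(I)C(=O)O[C@@H]1/C=C(/C)CCC2OCCO2
F6 | step 5 | (5R)-4-(hydroxymethyl)-3-iodo butenolide with the C5 dioxolanyl side chain | OCC1=C(I)C(=O)O[C@@H]1/C=C(/C)CCC2OCCO2
F7 | step 10 | (5R)-4-[1-hydroxy-4-(trimethylsilyl)but-3-yn-1-yl]-3-(TBS-oxymethyl) butenolide, carbinol epimers | C[Si](C)(C)C#CCC(O)C1=C(CO[Si](C)(C)C(C)(C)C)C(=O)O[C@@H]1/C=C(/C)CCC2OCCO2
F8 | step 10 | (5R)-4-[4-(trimethylsilyl)but-3-ynoyl]-3-(TBS-oxymethyl) butenolide | C[Si](C)(C)C#CCC(=O)C1=C(CO[Si](C)(C)C(C)(C)C)C(=O)O[C@@H]1/C=C(/C)CCC2OCCO2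
F9 | step 10 | (5R)-4-[(1S)-1-hydroxy-4-(trimethylsilyl)but-3-yn-1-yl]-3-(TBS-oxymethyl) butenolide | C[Si](C)(C)C#CC[C@H](O)C1=C(CO[Si](C)(C)C(C)(C)C)C(=O)O[C@@H]1/C=C(/C)CCC2OCCO2
F10 | step 16 | macrocyclic C1 triisopropylsilyl ether, bis-TBS (C1 epimers, 1S drawn) | C=C1C[C@H](O[Si](C)(C)C(C)(C)C)C2=C(CO[Si](C)(C)C(C)(C)C)C(=O)O[C@@H]2/C=C(/C)CC[C@@H]1O[Si](C(C)C)(C(C)C)C(C)C
F11 | step 16 | macrocyclic C1 triisopropylsilyl ether, C4 and C13 diol | C=C1C[C@H](O)C2=C(CO)C(=O)O[C@@H]2/C=C(/C)CC[C@@H]1O[Si](C(C)C)(C(C)C)C(C)C
F12 | step 16 | macrocyclic C1 triisopropylsilyl ether, C4 and C13 diacetate | C=C1C[C@H](OC(C)=O)C2=C(COC(C)=O)C(=O)O[C@@H]2/C=C(/C)CC[C@@H]1O[Si](C(C)C)(C(C)C)C(C)C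
F13 | step 16 | macrocyclic C1 allylic alcohol, C4 and C13 diacetate | C=C1C[C@H](OC(C)=O)C2=C(COC(C)=O)C(=O)O[C@@H]2/C=C(/C)CC[C@@H]1O
A1 | alternative 1 | (1S,2S)-1-(3-methoxyprop-1-en-2-yl)-4-methyl-2-{(1Z)-1-(PMB-oxy)-3-[(PMB-oxy)methyl]buta-1,3-dien-2-yl}cyclohex-3-en-1-ol | COCC(=C)[C@]1(O)CCC(C)=C[C@H]1/C(C(=C)COCc2ccc(OC)cc2)=C/OCc3ccc(OC)cc3
A2 | alternative 1 | ten-membered methylene ketone with the (4S)-PMB ether and an exocyclic diene | C=C1C[C@H](OCc2ccc(OC)cc2)/C(C(=C)COCc2ccc(OC)cc2)=C/C=C(/C)CCC1=O
A3 | alternative 2 | butenolide with an (R)-oxiranyl group on C5, the (Z)-alkenyl vinyl ketone chain on C6 and a primary TBS ether | C1O[C@@H]1C2=C(CO[Si](C)(C)C(C)(C)C)C(=O)O[C@@H]2/C=C(/C)CCC(=O)C=C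
A4 | alternative 2 | ten-membered (4S)-hydroxy methylene ketone fused to the butenolide, primary TBS ether | C=C1C[C@H](O)C2=C(CO[Si](C)(C)C(C)(C)C)C(=O)O[C@@H]2/C=C(/C)CCC1=O
A5 | alternative 3 | twelve-membered allyl β-keto lactone, bis-TBS | C=C1C[C@H](O[Si](C)(C)C(C)(C)C)C2=C(CO[Si](C)(C)C(C)(C)C)C(=O)O[C@@H]2/C=C(/C)COC(=O)CC1=O
A6 | alternative 3 | bis-TBS methylene ketone (same compound as 26) | C=C1C[C@H](O[Si](C)(C)C(C)(C)C)C2=C(CO[Si](C)(C)C(C)(C)C)C(=O)O[C@@H]2/C=C(/C)CCC1=O
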